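The numbers stand for no real mixture; the rest is arithmetic.

At late times I treat the flask as one balanced pool leaking slowly to product, so I reckon that leak first.

    intermediate D → product (k1 = 0.020 min⁻¹)
    intermediate A ⇌ intermediate C (K2 = 3.3, k2 = 0.16 min⁻¹)
    coupling partner + product ⇌ idle adduct, settled at all times (K3 = 11 M⁻¹)
    intermediate C ⇌ intermediate E (K4 = 0.32, k4 = 0.016 min⁻¹)
    substrate ⇌ intermediate A (K5 = 10, k5 = 0.31 min⁻¹)
    intermediate A ⇌ intermediate D (K6 = 0.93, k6 = 0.016 min⁻¹)
    substrate + coupling partner ⇌ intermediate B (K7 = 33 M⁻¹, k7 = 0.98 M⁻¹ min⁻¹)

| setting | south-west | south-east | west | north-east |
|---|---|---|---|---|
| substrate | 12 mM | 12 mM | 12 mM | 12 mM |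
| coupling partner | 4.00 equiv | 4.00 equiv (fed, over 1.00 h) | 4.00 equiv | 4.00 equiv |
| time | 2.0 h | 2.0 h |  |  |
| remark | everything together in a closed stirred flask, run for 2.0 h | all but coupling partner at the start; coupling partner goes in evenly over 1.00 h, the run ends at 2.0 h | one stirred flow tank at steady state, fed with the mixture as stated, mean residence time 20.0 h | one stirred flow tank at steady state, fed with the mixture as stated, mean residence time 2.0 h |

- the set-up with the highest amount of product at the outlet or at the end, in percent of the substrate put in ("none" if the first two lie within 2 percentage points) (south-west / south-east / west / north-east / none)
- amount of product at the outlet or at the end, in percent of the substrate put in, south-west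
- amount of product at the outlet or at the end, in percent of the substrate put in, south-east
- amount of product at the outlet or at the end, in percent of the substrate put in, west
- amount of product at the outlet or at the end, in percent of the substrate put in, north-east

- amounts and yields of product count idle adduct too
- the stated concentrations are those of everything mixed, before any reaction; amounts are the same in each set-up
- the feed brings no volume worth counting
- run time (south-west): 2.0 h

Per unit of intermediate A, the balanced pool holds 0.100 of substrate, 3.3 of intermediate C, 1.06 of intermediate E and 0.158 of intermediate B at the starting coupling partner. Its weight is W = 5.61, and intermediate C, the resting state, outweighs intermediate E. Product forms from intermediate D. Held steady, it turns intermediate A into product with a constant L = 0.00860 min⁻¹, the forward step into intermediate D times the share that goes on to product.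

Intermediate D also has weight, and this gives my bracket. With none, the pool drains at 0.00153 min⁻¹; with its full balance weight of 0.93, at 0.00131 min⁻¹. Its steady weight is 0.430, which lies between, so I commit to the drain constant κ, the leak L divided by the pool weight with steady intermediate D counted: κ = 0.00142 min⁻¹.

With the pool balanced, a steady tank of residence time τ turns κτ/(1+κτ) into product. For the west tank this gives 61.2% to 64.8%, and I commit to 63.1%. A batch taken as balanced from the start goes as 1 − exp(−κt) at run time t, which on this reckoning puts south-west between 14.6% and 16.8%. That batch figure is rough, since the run of 2.0 h is 2.78 times the half-life of intermediate C by its forward step into intermediate E alone, 0.72 h. I pick the west tank: its 20.0 h is ten times the 2.0 h of the other set-ups, and its low end stands above the batch top.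

The forecast also picks west, holding that “the yield is set mainly by contact time”. It gives 16.3% for south-west, 16.6% for south-east, 62.7% for west and 14.8% for north-east. Its west figure sits inside my bracket, and its south-west figure sits below my batch top.

The flask gives west as the best set-up, with 62.7% there, against 14.7% for south-west, 15.4% for south-east and 13.6% for north-east. The west reading lies 0.4 percentage points under my 63.1%, and intermediate B holds 1.29% of the charge in that tank. On the north-east tank, with a residence time of 2.0 h, the same κ gives 14.6%, and that tank reads 13.6% with 43.7% of the charge as intermediate C.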